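**Retrosynthetic overview**
1. Target 22 is a trans-fused hydroazulene: ring A = C1 (quaternary, CH3), C2, C3, C4 (isopropyl carbinol), C5 (H); ring B = C1, C5, C6 (isovalerate), C7, C8/C9 (methyl epoxide), C10 (acetate).
2. The strategy rests on the vicinal pair C1/C10 of ring B lying between C8=C9 (epoxide precursor) and a latent C5=C6 alkene (later H-5 and O-6), with C7 saturated: a cyclohepta-1,4-diene, the product of a [3,3] shift of a cis-divinylcyclopropane (ring C6–C7–C8).
3. Late disconnections: C6 ester; H-5/O-6 (hydroboration of C5=C6); C10 acetate; C4–isopropyl (organocerium on the C4 ketone); C8–C9 epoxide (delivered from C10–OH).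
4. Key disconnection: C1–C10, with C6–C8 reconnected, gives cyclopropane 12. Ring A is bought as 3-methylcyclopentenone, the cyclopropane is the second ring made, and ring B is closed last by ring expansion.
5. 12 comes from E-alkenylboronate 10 and alcohol 11; 10 from aldehyde 9, cyclopropylmethanol 8 and Z-dienol 7; 7 from iodoenone 2 and Z-boronate 6 (from prop-2-yn-1-ol).

Key step: step 9

Remark: locants C1–C10 are those of overview line 1; α is the face opposite the C1 methyl, β the face of that methyl; R/S labels quoted with these locants refer to the SMILES in the compound list.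

**Step 1**
Reactants: 1 3-methylcyclopent-2-en-1-one
Product: 2 2-iodo-3-methylcyclopent-2-en-1-one
Conditions: I2, pyridine, CH2Cl2, 0 °C → rt
Reagents that add atoms: iodine, II
Why: α-iodination of an enone by conjugate addition of pyridine, iodination of the enolate and loss of pyridine (Baylis–Hillman-type addition–elimination); β-substituted cyclic enones react, only more slowly.

**Step 2**
Reactants: 3 prop-2-yn-1-ol
Product: 5 (Z)-3-iodo-2-methylprop-2-en-1-ol, via alkenylmagnesium chelate 4 (not isolated)
Conditions: MeMgBr (2.5 equiv), CuI (10 mol %), THF, −10 °C → rt; then I2, −10 °C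
Reagents that add atoms: methylmagnesium bromide, C[Mg]Br; iodine, II
Why: copper-catalysed anti-carbomagnesiation of the propargylic alkoxide puts methyl on C2 and magnesium on C3 inside a five-membered alkoxide chelate, and iodinolysis with retention gives the Z iodide (iodine cis to CH2OH).

**Step 3**
Reactants: 5 (Z)-3-iodo-2-methylprop-2-en-1-ol
Product: 6 (Z)-2-methyl-3-(4,4,5,5-tetramethyl-1,3,2-dioxaborolan-2-yl)prop-2-en-1-ol
Conditions: B2pin2, PdCl2(PPh3)2 (3 mol %), PPh3, KOPh, toluene, 50 °C
Reagents that add atoms: bis(pinacolato)diboron, CC1(C)OB(OC1(C)C)B1OC(C)(C)C(C)(C)O1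
Why: Miyaura borylation of an alkenyl iodide proceeds with retention of the Z geometry and tolerates the free hydroxyl.

**Step 4**
Reactants: 2 2-iodo-3-methylcyclopent-2-en-1-one; 6 (Z)-2-methyl-3-(4,4,5,5-tetramethyl-1,3,2-dioxaborolan-2-yl)prop-2-en-1-ol
Product: 7 2-[(Z)-3-hydroxy-2-methylprop-1-en-1-yl]-3-methylcyclopent-2-en-1-one
Conditions: PdCl2(dppf) (5 mol %), K3PO4, THF/H2O, 50 °C
Reagents that add atoms: none
Why: Suzuki–Miyaura coupling of a 2-iodoenone with an alkenylboronate retains the alkene geometry, so the ring and CH2OH stay cis as the cis-cyclopropane later requires.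

**Step 5**
Reactants: 7 2-[(Z)-3-hydroxy-2-methylprop-1-en-1-yl]-3-methylcyclopent-2-en-1-one
Product: 8 2-[(1R,2S)-2-(hydroxymethyl)-2-methylcyclopropyl]-3-methylcyclopent-2-en-1-one
Conditions: Zn(CH2I)2·DME (from Et2Zn and CH2I2), (4R,5R)-2-butyl-N,N,N',N'-tetramethyl-1,3,2-dioxaborolane-4,5-dicarboxamide (1.2 equiv), CH2Cl2, −10 °C → rt
Reagents that add atoms: diiodomethane, ICI
Why: asymmetric Simmons–Smith cyclopropanation through the zinc alkoxide–dioxaborolane complex adds CH2 (C7) syn-stereospecifically to the allylic alkene only (the tetrasubstituted enone alkene is inert to the electrophilic carbenoid); the Z alkene fixes the cis ring/CH2OH relation, and the (4R,5R) ligand should set C8 as S and C6 as R by the sense of induction known for E- and Z-cinnamyl-type alcohols.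

**Step 6**
Reactants: 8 2-[(1R,2S)-2-(hydroxymethyl)-2-methylcyclopropyl]-3-methylcyclopent-2-en-1-one
Product: 9 (1S,2R)-1-methyl-2-(2-methyl-5-oxocyclopent-1-en-1-yl)cyclopropane-1-carbaldehyde
Conditions: Dess–Martin periodinane, CH2Cl2, 0 °C; used at once
Reagents that add atoms: none
Why: Dess–Martin oxidation under neutral conditions gives the non-enolisable aldehyde, which is kept cold and used directly because cis-2-alkenylcyclopropanecarbaldehydes can drift by a retro-Claisen [3,3] shift.

**Step 7**
Reactants: 9 (1S,2R)-1-methyl-2-(2-methyl-5-oxocyclopent-1-en-1-yl)cyclopropane-1-carbaldehyde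
Product: 10 3-methyl-2-[(1R,2R)-2-methyl-2-[(E)-2-(4,4,5,5-tetramethyl-1,3,2-dioxaborolan-2-yl)ethenyl]cyclopropyl]cyclopent-2-en-1-one
Conditions: CH2(Bpin)2, LiTMP (lithium 2,2,6,6-tetramethylpiperidide), THF, 0 °C; then 9, −78 °C → rt
Reagents that add atoms: bis(4,4,5,5-tetramethyl-1,3,2-dioxaborolan-2-yl)methane, CC1(C)OB(CB2OC(C)(C)C(C)(C)O2)OC1(C)C
Why: boron–Wittig olefination: the α-boryl carbanion adds to the aldehyde in preference to the hindered enone, and syn B–O elimination gives the trans alkenylboronate, a selectivity that is highest for α-branched aldehydes; this replaces an alkoxymethylene Wittig reaction, which would give E/Z mixtures.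

**Step 8**
Reactants: 10 3-methyl-2-[(1R,2R)-2-methyl-2-[(E)-2-(4,4,5,5-tetramethyl-1,3,2-dioxaborolan-2-yl)ethenyl]cyclopropyl]cyclopent-2-en-1-one; 11 (4-methoxyphenyl)methanol
Product: 12 2-[(1R,2S)-2-[(E)-2-[(4-methoxyphenyl)methoxy]ethenyl]-2-methylcyclopropyl]-3-methylcyclopent-2-en-1-one
Conditions: Cu(OAc)2 (2 equiv), Et3N (4 equiv), 11 (10 equiv), 4 Å MS, CH2Cl2, air, rt
Reagents that add atoms: none
Why: Chan–Lam-type copper-promoted C–O coupling of an alkenyl pinacolboronate with a primary alcohol gives the enol ether with retention (E) at room temperature; any 12 that rearranges early only becomes 13.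

**Step 9**
Reactants: 12 2-[(1R,2S)-2-[(E)-2-[(4-methoxyphenyl)methoxy]ethenyl]-2-methylcyclopropyl]-3-methylcyclopent-2-en-1-one
Product: 13 (3aS,4R)-4-[(4-methoxyphenyl)methoxy]-3a,6-dimethyl-3,3a,4,7-tetrahydroazulen-1(2H)-one
Conditions: toluene (0.02 M), solid K2CO3, sealed tube, 110–140 °C
Reagents that add atoms: none
Why: Thermal [3,3] sigmatropic shift of a cis-1,2-dialkenylcyclopropane (divinylcyclopropane–cycloheptadiene rearrangement, the closest known reaction type): in a boat transition state with both alkenes folded over C7, C1–C10 forms while C6–C8 breaks, driven by release of cyclopropane strain. Ring B is closed by this concerted expansion of the three-membered ring to the seven-membered ring, which leaves the C5=C6 and C8=C9 alkenes on either side of the saturated C7. Both new stereocentres are set by the boat: the ring A carbon C2 and the E-oxygen on C10 are the outward groups, the C1 methyl (held inward by the cyclopentene) and H-10 the inward ones, so methyl and C10–O end up trans, and the 6R,8S cyclopropane turns this into 1S,10R. The step needs the cis-cyclopropane (secured by the Z alkene of 7 and the syn cyclopropanation) and the E enol ether (secured by steps 7 and 8), since a Z ether would point oxygen inward and shut the boat. The inward methyl on a fully substituted terminus makes this a slow case, hence 110–140 °C; no cis alkyl C–H is placed for a competing homodienyl hydrogen shift, and the unsubstituted C7 leaves the boat otherwise unhindered. Solid K2CO3 keeps trace acid from the enol ether.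

**Step 10**
Reactants: 13 (3aS,4R)-4-[(4-methoxyphenyl)methoxy]-3a,6-dimethyl-3,3a,4,7-tetrahydroazulen-1(2H)-one
Product: 14 (3aS,4R)-4-hydroxy-3a,6-dimethyl-3,3a,4,7-tetrahydroazulen-1(2H)-one
Conditions: DDQ (1.3 equiv), CH2Cl2/pH 7 buffer (10:1), 0 °C
Reagents that add atoms: none
Why: oxidative cleavage of the 4-methoxybenzyl ether by DDQ (benzylic hydride abstraction, hydrolysis of the oxocarbenium ion); it is done at the enone stage, where the doubly allylic C7–H is deactivated by the conjugated carbonyl.

**Step 11**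
Reactants: 14 (3aS,4R)-4-hydroxy-3a,6-dimethyl-3,3a,4,7-tetrahydroazulen-1(2H)-one
Product: 15 8α,9α-epoxy-10α-hydroxy enone (14 with an oxirane on C8–C9 cis to the C10 hydroxyl; 1S,8R,9S,10S)
Conditions: VO(acac)2 (5 mol %), tBuOOH (1.5 equiv, decane), CH2Cl2, 0 °C → rt
Reagents that add atoms: tert-butyl hydroperoxide, CC(C)(C)OO
Why: vanadium-catalysed hydroxyl-directed epoxidation delivers oxygen to the face of C8=C9 syn to the allylic C10 hydroxyl (α), setting C8 and C9, while the electron-poor enone alkene C5=C6 does not react.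

**Step 12**
Reactants: 15 8α,9α-epoxy-10α-hydroxy enone
Product: 16 4β,10α-diol (isopropyl α on C4; C5=C6 alkene and 8α,9α-epoxide kept; 1S,4R,8R,9S,10S)
Conditions: iPrMgCl (4 equiv), CeCl3 (anhydrous, 4 equiv), THF, −78 → −40 °C; aq NH4Cl
Reagents that add atoms: isopropylmagnesium chloride, CC(C)[Mg]Cl
Why: organocerium 1,2-addition: the weakly basic iPrCeCl2 adds to the hindered, enolisable enone carbonyl without conjugate addition or γ-deprotonation at C7 (which would open the epoxide), one equivalent being spent on the C10 hydroxyl; attack should come from the α face because the boat-shaped ring B holds C10 near the enone plane and the C1 methyl almost perpendicular to it on the β face, giving the 4β-hydroxyl (4R).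

**Step 13**
Reactants: 16 4β,10α-diol
Product: 17 10α-acetate of 16 (C4 hydroxyl free)
Conditions: Ac2O (1.5 equiv), DMAP (0.1 equiv), pyridine, CH2Cl2, 0 °C → rt
Reagents that add atoms: acetic anhydride, CC(=O)OC(C)=O
Why: DMAP-catalysed acylation takes the secondary C10 hydroxyl and leaves the tertiary C4 hydroxyl, which is flanked by isopropyl and the ring fusion.

**Step 14**
Reactants: 17 10α-acetate of 16
Product: 18 4β-trimethylsilyl ether of 17
Conditions: 1-(trimethylsilyl)imidazole, CH2Cl2, rt → 40 °C
Reagents that add atoms: 1-(trimethylsilyl)imidazole, C[Si](C)(C)n1ccnc1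
Why: silylation of the tertiary allylic alcohol with a neutral, powerful silyl donor avoids acid (ionisation of the allylic carbinol, epoxide opening); the β-silyloxy group prevents alkoxyborane formation and adds to the shielding of the β face in the next step.

**Step 15**
Reactants: 18 4β-trimethylsilyl ether of 17
Product: 20 6α-alcohol with 5α-H (trans ring fusion; 1S,4R,5S,6S,8R,9S,10S), via C6 alkylborane 19 (not isolated)
Conditions: BH3·SMe2 (3 equiv), THF, 0 °C → rt; then NaBO3·4H2O, THF/H2O, rt
Reagents that add atoms: borane–dimethyl sulfide, [BH3-][S+](C)C; sodium perborate NaBO3·4H2O, [Na+].[Na+].O[B-]1(O)OO[B-](O)(O)OO1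
Why: hydroboration–oxidation: H–B adds syn across the trisubstituted C5=C6 with boron on the less substituted C6, and the C–B bond is oxidised with retention by the mild perborate (acetate and silyl ether survive); the borane should approach anti to the pseudo-axial C1 methyl and to the allylic C4 silyloxy group, as in hydroborations next to angular methyl groups, so H-5 and O-6 both become α (5S,6S).

**Step 16**
Reactants: 20 6α-alcohol
Product: 21 6α-(3-methylbutanoate) of 20
Conditions: (Me2CHCH2CO)2O (2 equiv), DMAP (0.2 equiv), Et3N, CH2Cl2, rt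
Reagents that add atoms: 3-methylbutanoic anhydride, CC(C)CC(=O)OC(=O)CC(C)C
Why: DMAP-catalysed (Steglich-type) acylation of the only free hydroxyl, the secondary C6–OH.

**Step 17**
Reactants: 21 6α-(3-methylbutanoate) of 20
Product: 22 CNP0137153.1 (10α-acetoxy-8α,9α-epoxy-4β-hydroxy-6α-(3-methylbutanoyloxy) trans-fused hydroazulene; 1S,4R,5S,6S,8R,9S,10S)
Conditions: TBAF (1.2 equiv), AcOH (1.2 equiv), THF, 0 °C → rt
Reagents that add atoms: none
Why: fluoride cleavage of the tertiary trimethylsilyl ether, buffered with acetic acid so that the esters neither migrate nor cleave and the epoxide stays closed.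

**Compound list**
1 | 3-methylcyclopent-2-en-1-one | CC1=CC(=O)CC1 | starting material
2 | 2-iodo-3-methylcyclopent-2-en-1-one | CC1=C(I)C(=O)CC1 | intermediate
3 | prop-2-yn-1-ol | C#CCO | starting material
4 | alkenylmagnesium alkoxide chelate (4-methyl-2,5-dihydro-1,2-oxamagnesole, not isolated) | CC1=C[Mg]OC1 | intermediate
5 | (Z)-3-iodo-2-methylprop-2-en-1-ol | I/C=C(/C)CO | intermediate
6 | (Z)-2-methyl-3-(4,4,5,5-tetramethyl-1,3,2-dioxaborolan-2-yl)prop-2-en-1-ol | CC1(C)OB(/C=C(/C)CO)OC1(C)C | intermediate
7 | 2-[(Z)-3-hydroxy-2-methylprop-1-en-1-yl]-3-methylcyclopent-2-en-1-one | CC1=C(/C=C(/C)CO)C(=O)CC1 | intermediate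
8 | 2-[(1R,2S)-2-(hydroxymethyl)-2-methylcyclopropyl]-3-methylcyclopent-2-en-1-one (cis; C6 R, C8 S) | OC[C@@]1(C)C[C@H]1C1=C(C)CCC1=O | intermediate
9 | (1S,2R)-1-methyl-2-(2-methyl-5-oxocyclopent-1-en-1-yl)cyclopropane-1-carbaldehyde | O=C[C@@]1(C)C[C@H]1C1=C(C)CCC1=O | intermediate
10 | 3-methyl-2-[(1R,2R)-2-methyl-2-[(E)-2-(4,4,5,5-tetramethyl-1,3,2-dioxaborolan-2-yl)ethenyl]cyclopropyl]cyclopent-2-en-1-one | CC1(C)OB(/C=C/[C@@]2(C)C[C@H]2C2=C(C)CCC2=O)OC1(C)C | intermediate
11 | (4-methoxyphenyl)methanol | COc1ccc(CO)cc1 | starting material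
12 | 2-[(1R,2S)-2-[(E)-2-[(4-methoxyphenyl)methoxy]ethenyl]-2-methylcyclopropyl]-3-methylcyclopent-2-en-1-one | COc1ccc(CO/C=C/[C@@]2(C)C[C@H]2C3=C(C)CCC3=O)cc1 | intermediate
13 | (3aS,4R)-4-[(4-methoxyphenyl)methoxy]-3a,6-dimethyl-3,3a,4,7-tetrahydroazulen-1(2H)-one (C1 S, C10 R) | COc1ccc(CO[C@@H]2C=C(C)CC=C3[C@]2(C)CCC3=O)cc1 | intermediate
14 | (3aS,4R)-4-hydroxy-3a,6-dimethyl-3,3a,4,7-tetrahydroazulen-1(2H)-one | O[C@@H]1C=C(C)CC=C2[C@]1(C)CCC2=O | intermediate
15 | 8α,9α-epoxy-10α-hydroxy enone (1S,8R,9S,10S) | O[C@@H]1[C@@H]2O[C@]2(C)CC=C2[C@]1(C)CCC2=O | intermediate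
16 | 4β,10α-diol with 4α-isopropyl, C5=C6 and 8α,9α-epoxide (1S,4R,8R,9S,10S) | O[C@@H]1[C@@H]2O[C@]2(C)CC=C2[C@]1(C)CC[C@@]2(O)C(C)C | intermediate
17 | 10α-acetate of 16 | CC(=O)O[C@@H]1[C@@H]2O[C@]2(C)CC=C2[C@]1(C)CC[C@@]2(O)C(C)C | intermediate
18 | 4β-trimethylsilyl ether of 17 | CC(=O)O[C@@H]1[C@@H]2O[C@]2(C)CC=C2[C@]1(C)CC[C@@]2(O[Si](C)(C)C)C(C)C | intermediate
19 | C6 alkylborane from 18 (BH2 α on C6, H α on C5; not isolated) | CC(=O)O[C@@H]1[C@@H]2O[C@]2(C)C[C@H](B)[C@@H]2[C@]1(C)CC[C@@]2(O[Si](C)(C)C)C(C)C | intermediate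
20 | 6α-alcohol with 5α-H (1S,4R,5S,6S,8R,9S,10S) | CC(=O)O[C@@H]1[C@@H]2O[C@]2(C)C[C@H](O)[C@@H]2[C@]1(C)CC[C@@]2(O[Si](C)(C)C)C(C)C | intermediate
21 | 6α-(3-methylbutanoate) of 20 | CC(=O)O[C@@H]1[C@@H]2O[C@]2(C)C[C@H](OC(=O)CC(C)C)[C@@H]2[C@]1(C)CC[C@@]2(O[Si](C)(C)C)C(C)C | intermediate
22 | CNP0137153.1 (1S,4R,5S,6S,8R,9S,10S) | CC(=O)O[C@@H]1[C@@H]2O[C@]2(C)C[C@H](OC(=O)CC(C)C)[C@@H]2[C@]1(C)CC[C@@]2(O)C(C)C | target

**Totals**
Total step count: 17. Longest linear sequence: 16 steps (3 to 22, steps 2–17); step 1 is the only step of the other branch.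

**Steps most likely to fail**

Step 9. The [3,3] shift may be too slow, because the inward methyl sits on a fully substituted terminus. At the temperature then needed, the acid- and heat-labile enol ether can hydrolyse or isomerise, and the skipped diene of 13 can drift into conjugation faster than 12 rearranges. The fallback sets out from 10 and rearranges the alkenylboronate itself, which carries the same E (outward) substituent but is thermally robust (o-xylene, 140–160 °C), to the C10-boryl dienone F1. Oxidation of the allylic C–B bond with retention (NaBO3·4H2O, THF/H2O) comes back to the route at 14; steps 8 and 10 fall away.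

Step 15. Facial selectivity may be poor: the α face that must be attacked is the inner face of the boat-shaped ring B and carries the C4 isopropyl group and the nearby epoxide oxygen, so borane may add from β and give the cis-fused 5β-H/6β-OH isomer. Slow reduction of the epoxide by the borane would add to the loss. The fallback sets out from 13 and comes back at 22.
- Isopropyl is added to 13 under the conditions of step 12 to give the tertiary allylic alcohol F3.
- VO(acac)2/tBuOOH, directed by the C4 hydroxyl, gives the 5β,6β-epoxide F4.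
- Titanocene-mediated reductive opening (Cp2TiCl2, Zn dust, 1,4-cyclohexadiene, THF) forms the tertiary C5 radical, which should take hydrogen on the α face, away from the three β groups around it (C1 methyl and the titanium-bound oxygens on C4 and C6), giving the 5α-H 4β,6β-diol F5.
- Dess–Martin oxidation (neutral, cold) gives the hydroxy ketone F6; Me4NBH(OAc)3 in MeCN/AcOH, bound to the 4β-hydroxyl, delivers hydride to the β face of C6 (Evans–Saksena anti reduction) to give the 4β,6α-diol F7.
- Acylation of the secondary hydroxyl as in step 16 gives the isovalerate F8; DDQ frees the C10 alcohol F9; VO(acac)2/tBuOOH gives the 8α,9α-epoxide F10; acetylation as in step 13 gives 22.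

Step 12. Enolisation (at C3, or at C7 with loss of the epoxide) and β-hydride reduction by the branched reagent may outrun addition to the hindered conjugated ketone, and the α-face preference may erode with so bulky a nucleophile. The fallback sets out from 15: the smaller sp2 reagent CH2=C(CH3)MgBr with CeCl3, which has no β-hydrogen, should give the isopropenyl carbinol F2. Hydrogenation over RhCl(PPh3)3 (H2, benzene, rt) should saturate only the 1,1-disubstituted alkene and come back to the route at 16.

**Further compounds**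
F1 | step 9 | C10-boryl dienone (13 with the pinacolboryl group in place of the C10 oxygen substituent, same spatial arrangement) | CC1(C)OB(OC1(C)C)[C@@H]1C=C(C)CC=C2[C@]1(C)CCC2=O
F2 | step 12 | isopropenyl carbinol (16 with prop-1-en-2-yl in place of isopropyl) | O[C@@H]1[C@@H]2O[C@]2(C)CC=C2[C@]1(C)CC[C@@]2(O)C(C)=C
F3 | step 15 | tertiary allylic alcohol (13 after α-face addition of isopropyl to C4; 4β-OH) | COc1ccc(CO[C@@H]2C=C(C)CC=C3[C@]2(C)CC[C@@]3(O)C(C)C)cc1
F4 | step 15 | 5β,6β-epoxide of F3 | COc1ccc(CO[C@@H]2C=C(C)C[C@H]3O[C@@]34[C@]2(C)CC[C@@]4(O)C(C)C)cc1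
F5 | step 15 | 4β,6β-diol with 5α-H | COc1ccc(CO[C@@H]2C=C(C)C[C@@H](O)[C@@H]3[C@]2(C)CC[C@@]3(O)C(C)C)cc1
F6 | step 15 | 4β-hydroxy 6-ketone with 5α-H | COc1ccc(CO[C@@H]2C=C(C)CC(=O)[C@@H]3[C@]2(C)CC[C@@]3(O)C(C)C)cc1
F7 | step 15 | 4β,6α-diol with 5α-H | COc1ccc(CO[C@@H]2C=C(C)C[C@H](O)[C@@H]3[C@]2(C)CC[C@@]3(O)C(C)C)cc1
F8 | step 15 | 6α-(3-methylbutanoate) of F7 | COc1ccc(CO[C@@H]2C=C(C)C[C@H](OC(=O)CC(C)C)[C@@H]3[C@]2(C)CC[C@@]3(O)C(C)C)cc1
F9 | step 15 | C10 alcohol from F8 | O[C@@H]1C=C(C)C[C@H](OC(=O)CC(C)C)[C@@H]2[C@]1(C)CC[C@@]2(O)C(C)C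
F10 | step 15 | 8α,9α-epoxide of F9 | O[C@@H]1[C@@H]2O[C@]2(C)C[C@H](OC(=O)CC(C)C)[C@@H]2[C@]1(C)CC[C@@]2(O)C(C)C
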